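Assumption (chemistry): the SMILES is read as the C2-symmetric, all-cis (2S,3S,6R; 2′S,3′S,6′R) diolide (the alkaloid azimine). Locants used throughout, also for acyclic precursors: in each half N1, C2 (methyl-bearing), C3 (oxygen-bearing), C4, C5, C6 for the piperidine, C7–C11 for the pentamethylene tether and C12 for the ester carbonyl; primes mark the second half. In the alkene precursors C10 is the internal carbon of the 1-alkene and C11 the α-carbon of the acrylate; the two terminal methylene carbons are lost. Pent-4-enylmagnesium bromide (6) is taken as the commercial THF solution.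

## Analysis of the target

The target is a C2-symmetric tricycle: two all-cis 2-methyl-3-acyloxy-6-alkylpiperidines (ring A: N1, C2–C6; ring B: N1′, C2′–C6′) set into a 22-membered diolide (ring C: O3–C3–C4–C5–C6–C7…C11–C12(=O)–O3′ and its primed repeat), so that ring C spans the 3,6-positions of each piperidine. There are six stereocentres, three per half and identical in both halves (2S,3S,6R): C2 and C3 form a syn vicinal amino alcohol, and C6 is cis to both, 1,3 to C2 across N1 and 1,4 to C3. The halves are joined head to tail (the C12 acid of one half esterifies O3 of the other), so one three-centre problem has to be solved once and expressed twice. The sensitive groups are two basic secondary amines, each β to an ester oxygen (O→N acyl transfer, aminolysis, catalyst poisoning), and two esters of hindered secondary alcohols; the C7–C11 tethers are unfunctionalised. The difficulty lies in closing the 22-membered ring C head to tail against open-chain oligomers and against the 11-membered ring that one half alone could form. In the usual order this ring closure is attempted last, on N-protected piperidines that have already cost a long sequence. The feature that invites a different cut is twofold. N1–C6 (and N1′–C6′) is the one bond of rings A and B whose removal leaves ring C untouched and reveals a δ-amino ketone (nitrogen on C2, carbonyl at C6). C10–C11 lies α,β to the ester carbonyl C12, so a polarity-matched acrylate/1-alkene pair can be hidden in each tether.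

## Retrosynthetic reasoning

Disconnection 1 (16 to 12). The N1–C6 bond of ring A and the N1′–C6′ bond of ring B are cut first. Going back through bis(imine) 15 and bis(amino ketone) 14, masking both nitrogens as benzyl carbamates (13) and adding unsaturation at C10=C11 and C10′=C11′ leads to 12. Both basic nitrogens and two of the six stereocentres disappear, and ring C is kept. The forward reaction is a single hydrogenation that has to saturate two alkenes, release two amines, close rings A and B and set C6 and C6′ cis to the existing C2/C3 substituents.

Disconnection 2 (12 to 10). Ring C is cut at C10=C11′ and C10′=C11. These bonds lie next to the ester carbonyls, so the cut gives two identical acyclic halves 10, each with an electron-poor acrylate on O3 and an electron-rich 1-alkene at C10. In olefin metathesis these partners prefer each other over themselves, which makes head-to-tail union an intrinsic property of the monomer. A cut at the ester C–O bonds would need a hydroxy acid and an activation step and offers no such bias. The forward reaction must join two molecules head to tail (through 11) and close the 22-membered ring in the same flask, in preference to the strained 11-membered ring from one molecule and to oligomers.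

Disconnection 3 (10 to 8 and 9). The acrylate C–O bond is cut, which leaves the γ-hydroxy ketone 8 and the acyl donor 9. The forward reaction is a simple O-acylation placed directly before the key step, so the polymerisable acrylate is carried through no other operation.

Disconnection 4 (8 to 5 and 6). The C6–C7 bond is cut. Lactone 5 serves as a γ-hydroxy acyl donor that delivers C6 at the ketone oxidation level and keeps O3 tied up until it is needed; 6 brings C7–C10 and the 1-alkene. The forward reaction must stop at mono-addition, which is secured by passing through the N-methoxy-N-methyl amide 7 in the same pot.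

Disconnection 5 (5 to 2 and 3). The C3–C4 bond is cut. A three-carbon homoenolate from 3 adds to aldehyde 2 (through hydroxy ester 4) and creates C3 under the control of C2. The forward reaction has to give the 2,3-syn relationship, which calls for chelation control by the carbamate.

Disconnection 6 (2 to 1). An oxidation-level adjustment only: C2 and its methyl group come from the chiral pool in 1, and the aldehyde is generated without base just before use.

## Alternatives that were turned down

Alternative 1: (the textbook route) Disconnection of both lactone C–O bonds (O3–C12′ and O3′–C12) to two molecules of the N-protected hydroxy acid A1. The forward key step is a double-activation macrodilactonisation of Yamaguchi or Corey–Nicolaou type to the bis(carbamate) A2, followed by hydrogenolysis. It was turned down on step economy and on where the risk falls. A1 carries a complete all-cis piperidine with three stereocentres and an N-protecting group that is installed and removed only to permit the esterification. Its preparation is several times longer than that of the acyclic monomer 10, and the one entropically difficult operation is then tried on the most expensive intermediate. The N-acyl group also forces the C2 and C6 substituents of A1 axial (allylic 1,3-strain), so the hydroxyl to be acylated is flanked by an axial methyl group. Nothing in A1 favours the dimer over oligomers beyond dilution.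

Alternative 2: Removal of all six stereocentres by retro-hydrogenation to the bis(pyridine) diolide A3. The forward key step is a global cis-hydrogenation of two 2,3,6-trisubstituted pyridine rings (PtO2 or Rh/C in acid). The precursor is attractively flat, but the step cannot give the single enantiomer. Each ring would be reduced all-cis but with no absolute control, and the two rings sit eleven atoms apart in a flexible macrocycle and cannot relay chirality, so a statistical mixture of the racemic C2 isomer and the meso isomer is expected. No established asymmetric hydrogenation sets three centres on a 3-acyloxy-2,6-dialkylpyridine. The pyridin-3-yl esters of A3 are also aryl esters, open to C–O hydrogenolysis and to acyl transfer onto the first amine formed.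

Alternative 3: Disconnection at C6≡C7 and C6′≡C7′ together with N1–C6. The forward key step is an alkyne-metathesis cyclodimerisation of the diyne ester A4 to the macrocyclic diyne A5, followed by N-deprotection, double 6-exo-dig hydroamination to the bis(imine) 15 and reduction. It was turned down because the two methyl-capped dialkyl alkynes of A4 are electronically and sterically alike, so metathesis has no head-to-tail preference. The head-to-head cyclodimer (C6≡C6′ and C7≡C7′), of the same ring size and strain, would form statistically and has the wrong constitution. In addition, the primary amines have to be set free next to the esters before a metal-catalysed step, and both alkyne fragments of A4 need separate syntheses. The chosen route gets head-to-tail selectivity from acrylate/1-alkene polarity and brings C6 in at the ketone level.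

Key step: step 5

## Route

Step 1
Reactants: 1 benzyl N-[(2S)-1-hydroxypropan-2-yl]carbamate (N-Cbz-L-alaninol)
Product: 2 benzyl N-[(2S)-1-oxopropan-2-yl]carbamate
Conditions: TEMPO (10 mol %), PhI(OAc)2 (1.1 equiv), CH2Cl2, rt; aq. Na2S2O3/NaHCO3 wash; crude used at once
Reagents that add atoms: none
Why: Nitroxyl-catalysed (oxoammonium) oxidation of the primary alcohol stops at the aldehyde and runs without base, so the C2 stereocentre taken from the chiral pool should not epimerise; the labile aldehyde is neither stored nor chromatographed.

Step 2
Reactants: 2 benzyl N-[(2S)-1-oxopropan-2-yl]carbamate; 3 (1-ethoxycyclopropoxy)trimethylsilane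
Product: 5 benzyl N-[(1S)-1-[(2S)-5-oxooxolan-2-yl]ethyl]carbamate, via hydroxy ester 4 (not isolated)
Conditions: 3 (2 equiv), TiCl4 (2 equiv), CH2Cl2, rt, 30 min; then 2, −40 → 0 °C; H2O; then PPTS (cat.), toluene, 80 °C
Reagents that add atoms: none
Why: TiCl4 opens 3 to the trichlorotitanium homoenolate of ethyl propanoate, which adds to the aldehyde (homoenolate addition of the Nakamura–Kuwajima type); titanium holds aldehyde and carbamate in a Cram-type chelate, so C4 enters past the C2–H and the 2,3-syn (3S) alcohol is expected to predominate. Acid then closes the γ-lactone with loss of ethanol, and the lactone is the stage at which any 3R epimer would be removed by chromatography or crystallisation.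

Step 3
Reactants: 5 benzyl N-[(1S)-1-[(2S)-5-oxooxolan-2-yl]ethyl]carbamate; 6 pent-4-enylmagnesium bromide
Product: 8 benzyl N-[(2S,3S)-3-hydroxy-6-oxoundec-10-en-2-yl]carbamate, via hydroxy Weinreb amide 7 (not isolated)
Conditions: MeNH(OMe)·HCl (2.2 equiv), iPrMgCl (4.3 equiv), THF, −20 °C; then 6 (3 equiv), −20 → 0 °C; sat. aq. NH4Cl
Reagents that add atoms: none
Why: The chloromagnesium amide of N,O-dimethylhydroxylamine opens the lactone to the Weinreb amide (as its magnesium alkoxide), and the Grignard reagent then adds only once because the N-methoxy chelate survives until the quench (one-pot ester-to-ketone conversion through a Weinreb amide). No stereocentre is touched, and the carbamate is protected in situ as its N-magnesium salt.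

Step 4
Reactants: 8 benzyl N-[(2S,3S)-3-hydroxy-6-oxoundec-10-en-2-yl]carbamate; 9 acryloyl chloride
Product: 10 (2S,3S)-2-(benzyloxycarbonylamino)-6-oxoundec-10-en-3-yl prop-2-enoate
Conditions: 9 (1.5 equiv), iPr2NEt (2 equiv), CH2Cl2, −20 → 0 °C
Reagents that add atoms: none
Why: O-Acylation of the secondary alcohol by an acid chloride; the carbamate N–H is not acylated under these conditions, and a γ-acyloxy ketone has no pathway for β-elimination.

Step 5
Reactants: 10 (2S,3S)-2-(benzyloxycarbonylamino)-6-oxoundec-10-en-3-yl prop-2-enoate (two molecules)
Product: 12 (3E,11S,14E,22S)-11,22-bis[(1S)-1-(benzyloxycarbonylamino)ethyl]-1,12-dioxacyclodocosa-3,14-diene-2,8,13,19-tetraone, via linear head-to-tail dimer 11 (not isolated)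
Conditions: second-generation Hoveyda–Grubbs catalyst [RuCl2(H2IMes)(=CH-C6H4-2-OiPr)] (2 × 5 mol %), 1,4-benzoquinone (10 mol %), toluene (0.02 M), 80 °C, argon sparge
Reagents that add atoms: none
Why: Olefin cross-metathesis run as a head-to-tail cyclodimerisation: the ruthenium alkylidene loads onto the electron-rich C10 1-alkene of one molecule of 10 and is passed to the electron-poor acrylate of a second (Chauvin [2+2]/retro-[2+2] cycle) to give linear dimer 11, whose remaining 1-alkene and acrylate then meet in a ring-closing metathesis. The closest known reaction type is the metathetic cyclodimerisation of ω-alkenyl acrylates to C2-symmetric macrodiolides. Ring C (22-membered) is closed by ring-closing metathesis at C10′=C11, a strain-free large-ring closure; no stereocentre is formed, and the E geometry of the two enoates is erased in step 6. Head-to-tail selectivity is needed and is secured by the substrate: acrylate–acrylate coupling is kinetically negligible, and 1-alkene homodimers stay competent donors that are funnelled on to the enoates, which are the thermodynamic sink. Dimer-versus-monomer selectivity rests on strain, because direct closure of 10 would have to place a planar E-enoate in an 11-membered ring. Dimer-versus-oligomer selectivity is set by concentration, and 1,4-benzoquinone suppresses ruthenium hydride chain-walking that would shorten the tether. The carbamate N–H, the C6 ketone and the esters are inert to the catalyst, which is the reason for carrying nitrogen as a non-basic carbamate and leaving rings A and B open at this stage.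

Step 6
Reactants: 12 (3E,11S,14E,22S)-11,22-bis[(1S)-1-(benzyloxycarbonylamino)ethyl]-1,12-dioxacyclodocosa-3,14-diene-2,8,13,19-tetraone
Product: 16 azimine (all-cis 2S,3S,6R in each half; target), via saturated bis(carbamate) 13 (not isolated), via bis(amino ketone) 14 (not isolated), via bis(cyclic imine) 15 (not isolated)
Conditions: H2 (1–4 atm), 10% Pd/C, EtOAc–AcOH (10:1), rt; filter; aq. NaHCO3
Reagents that add atoms: none
Why: Hydrogenation saturates both enoates and hydrogenolyses both benzyl carbamates, and the freed C2 amines condense with the C6 ketones five atoms away to six-membered cyclic imines that are reduced in situ, the hydrogenolytic reductive amination long used for all-cis 2-methyl-6-alkylpiperidin-3-ols. Hydrogen is delivered to C6 from the face opposite the cis C2 methyl and C3 acyloxy groups, so the C7 chain ends cis to both (6R and 6′R), each half being controlled by its own C2/C3 centres. Acetic acid keeps the transient primary amines protonated, which disfavours O→N acyl transfer while it catalyses iminium formation.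

## Compound list

1 | benzyl N-[(2S)-1-hydroxypropan-2-yl]carbamate (N-Cbz-L-alaninol) | C[C@H](NC(=O)OCc1ccccc1)CO | starting material
2 | benzyl N-[(2S)-1-oxopropan-2-yl]carbamate | C[C@H](NC(=O)OCc1ccccc1)C=O | intermediate
3 | (1-ethoxycyclopropoxy)trimethylsilane | CCOC1(CC1)O[Si](C)(C)C | starting material
4 | ethyl (4S,5S)-5-(benzyloxycarbonylamino)-4-hydroxyhexanoate | C[C@H](NC(=O)OCc1ccccc1)[C@@H](O)CCC(=O)OCC | intermediate (not isolated)
5 | benzyl N-[(1S)-1-[(2S)-5-oxooxolan-2-yl]ethyl]carbamate | C[C@H](NC(=O)OCc1ccccc1)[C@@H]1CCC(=O)O1 | intermediate
6 | pent-4-enylmagnesium bromide | C=CCCC[Mg]Br | starting material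
7 | benzyl N-[(2S,3S)-3-hydroxy-6-[methoxy(methyl)amino]-6-oxohexan-2-yl]carbamate (formed as its magnesium alkoxide) | C[C@H](NC(=O)OCc1ccccc1)[C@@H](O)CCC(=O)N(C)OC | intermediate (not isolated)
8 | benzyl N-[(2S,3S)-3-hydroxy-6-oxoundec-10-en-2-yl]carbamate | C[C@H](NC(=O)OCc1ccccc1)[C@@H](O)CCC(=O)CCCC=C | intermediate
9 | acryloyl chloride | C=CC(=O)Cl | starting material
10 | (2S,3S)-2-(benzyloxycarbonylamino)-6-oxoundec-10-en-3-yl prop-2-enoate | C[C@H](NC(=O)OCc1ccccc1)[C@@H](OC(=O)C=C)CCC(=O)CCCC=C | intermediate
11 | (2S,3S)-2-(benzyloxycarbonylamino)-6-oxoundec-10-en-3-yl (2E,10S,11S)-11-(benzyloxycarbonylamino)-7-oxo-10-(prop-2-enoyloxy)dodec-2-enoate (linear head-to-tail dimer) | C[C@H](NC(=O)OCc1ccccc1)[C@@H](OC(=O)C=C)CCC(=O)CCC/C=C/C(=O)O[C@@H](CCC(=O)CCCC=C)[C@H](C)NC(=O)OCc1ccccc1 | intermediate (not isolated)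
12 | (3E,11S,14E,22S)-11,22-bis[(1S)-1-(benzyloxycarbonylamino)ethyl]-1,12-dioxacyclodocosa-3,14-diene-2,8,13,19-tetraone | C[C@H](NC(=O)OCc2ccccc2)[C@@H]1CCC(=O)CCC/C=C/C(=O)O[C@@H](CCC(=O)CCC/C=C/C(=O)O1)[C@H](C)NC(=O)OCc3ccccc3 | intermediate
13 | (11S,22S)-11,22-bis[(1S)-1-(benzyloxycarbonylamino)ethyl]-1,12-dioxacyclodocosane-2,8,13,19-tetraone | C[C@H](NC(=O)OCc2ccccc2)[C@@H]1CCC(=O)CCCCCC(=O)O[C@@H](CCC(=O)CCCCCC(=O)O1)[C@H](C)NC(=O)OCc3ccccc3 | intermediate (not isolated)
14 | (11S,22S)-11,22-bis[(1S)-1-aminoethyl]-1,12-dioxacyclodocosane-2,8,13,19-tetraone | C[C@H](N)[C@@H]1CCC(=O)CCCCCC(=O)O[C@@H](CCC(=O)CCCCCC(=O)O1)[C@H](C)N | intermediate (not isolated)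
15 | bis(2,3,4,5-tetrahydropyridine) diolide: 16 with N1=C6 and N1′=C6′ double bonds, (2S,3S,2′S,3′S) | C[C@@H]1N=C2CCCCCC(=O)O[C@H]3CCC(CCCCCC(=O)O[C@H]1CC2)=N[C@H]3C | intermediate (not isolated)
16 | azimine, the (2S,3S,6R,2′S,3′S,6′R) 22-membered diolide of 6-(5-hydroxy-6-methylpiperidin-2-yl)hexanoic acid | C[C@@H]1N[C@@H]2CCCCCC(=O)O[C@H]3CC[C@@H](CCCCCC(=O)O[C@H]1CC2)N[C@H]3C | target

## Step count and least certain steps

Total step count: 6. Longest linear sequence: 6 steps (1 to 16); there is no convergent branch, since 3, 6 and 9 are commercial.

Step 5 (key step). The likely failure is loss of ring-size control: chain growth to open-chain or larger cyclic oligomers if ring closure of 11 is slower than further intermolecular metathesis, or closure of 10 on itself if the concentration is set too low. Enoates re-enter metathesis only sluggishly, so errors are not fully corrected by equilibration. Double-bond migration by ruthenium hydrides would also give ring-contracted homologues. Fallback: the macrocycle is closed at the ester C–O bonds instead, with the acyclic design kept. From 8, cross-metathesis with acrylic acid (same ruthenium catalyst, CH2Cl2, 40 °C) would give the seco acid (2E,10S,11S)-11-(benzyloxycarbonylamino)-10-hydroxy-7-oxododec-2-enoic acid F1. A Shiina macrodilactonisation of F1 (2-methyl-6-nitrobenzoic anhydride, DMAP, CH2Cl2, slow addition, rt) should then deliver the cyclic dimer, and the route is rejoined at 12.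

Step 6. Three processes may interfere:
- Acyl transfer from O3 to the neighbouring primary amine, if imine formation is slower than expected.
- Amine-mediated carbocyclisation (C5 onto C10), if carbamate cleavage were to outrun enoate saturation.
- Incomplete facial selectivity at C6 in one of the two rings.

Fallback: from 12, catalytic TsOH (toluene, 4 Å molecular sieves, 60 °C) would first close each δ-keto carbamate to its six-membered enecarbamate, giving the bis(N-benzyloxycarbonyl-1,2,3,4-tetrahydropyridine) diolide F2. Hydrogenation of F2 over 10% Pd/C then saturates the enoates and unmasks a nitrogen that is already in the ring, so no primary amine is ever free next to the ester. Either order of C=C reduction and carbamate cleavage should lead to the all-cis ring, and the route is rejoined at 16.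

Step 2. The risks are poor facial selectivity (Felkin–Anh addition competing with the chelate) and partial epimerisation of 2 under the Lewis acid. Fallback with reagent control: from 2, allylboration with (−)-B-allyldiisopinocampheylborane (the (+)-α-pinene-derived antipode, expected by the usual model to give the 3S alcohol; Et2O, −78 °C, oxidative work-up) would give benzyl N-[(2S,3S)-3-hydroxyhex-5-en-2-yl]carbamate F3. Hydroboration of the 1-alkene (9-BBN; H2O2, NaOH) would give the diol benzyl N-[(2S,3S)-3,6-dihydroxyhexan-2-yl]carbamate F4, and TEMPO/PhI(OAc)2 oxidative lactonisation of this 1,4-diol returns to 5.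

Step 3. The risks are incomplete aminolysis followed by double addition of 6 to residual lactone, and attack of the C3 magnesium alkoxide on the carbamate (cyclic carbamate formation) if the mixture warms. Fallback in separate, protected stages: from 5, aminolysis with MeNH(OMe)·HCl/AlMe3 (CH2Cl2, 0 °C) and isolation of 7, then silylation (Et3SiCl, imidazole, DMF) to benzyl N-[(2S,3S)-6-[methoxy(methyl)amino]-6-oxo-3-(triethylsilyloxy)hexan-2-yl]carbamate F5. Addition of 6 (THF, 0 °C) would give benzyl N-[(2S,3S)-6-oxo-3-(triethylsilyloxy)undec-10-en-2-yl]carbamate F6, and desilylation (HF·pyridine, THF) rejoins the route at 8.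

## Further compounds

F1 | step 5 | (2E,10S,11S)-11-(benzyloxycarbonylamino)-10-hydroxy-7-oxododec-2-enoic acid | C[C@H](NC(=O)OCc1ccccc1)[C@@H](O)CCC(=O)CCC/C=C/C(=O)O
F2 | step 6 | bis(N-benzyloxycarbonyl-1,2,3,4-tetrahydropyridine) (E,E)-bis(enoate) diolide (12 less two H2O, with N1–C6 bonds and C5=C6 double bonds in both halves) | C[C@@H]1N(C(=O)OCc4ccccc4)C=2CCC/C=C/C(=O)O[C@H]3CC=C(CCC/C=C/C(=O)O[C@H]1CC=2)N(C(=O)OCc5ccccc5)[C@H]3C
F3 | step 2 | benzyl N-[(2S,3S)-3-hydroxyhex-5-en-2-yl]carbamate | C[C@H](NC(=O)OCc1ccccc1)[C@@H](O)CC=C
F4 | step 2 | benzyl N-[(2S,3S)-3,6-dihydroxyhexan-2-yl]carbamate | C[C@H](NC(=O)OCc1ccccc1)[C@@H](O)CCCO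
F5 | step 3 | benzyl N-[(2S,3S)-6-[methoxy(methyl)amino]-6-oxo-3-(triethylsilyloxy)hexan-2-yl]carbamate | C[C@H](NC(=O)OCc1ccccc1)[C@@H](O[Si](CC)(CC)CC)CCC(=O)N(C)OC
F6 | step 3 | benzyl N-[(2S,3S)-6-oxo-3-(triethylsilyloxy)undec-10-en-2-yl]carbamate | C[C@H](NC(=O)OCc1ccccc1)[C@@H](O[Si](CC)(CC)CC)CCC(=O)CCCC=C
A1 | alternative 1 | 6-[(2R,5S,6S)-1-(benzyloxycarbonyl)-5-hydroxy-6-methylpiperidin-2-yl]hexanoic acid | O[C@H]1CC[C@@H](CCCCCC(=O)O)N(C(=O)OCc2ccccc2)[C@H]1C
A2 | alternative 1 | N1,N1′-bis(benzyloxycarbonyl) derivative of 16 | C[C@@H]1N(C(=O)OCc4ccccc4)[C@@H]2CCCCCC(=O)O[C@H]3CC[C@@H](CCCCCC(=O)O[C@H]1CC2)N(C(=O)OCc5ccccc5)[C@H]3C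
A3 | alternative 2 | 22-membered bis(pyridine) diolide (head-to-tail dilactone of 6-(5-hydroxy-6-methylpyridin-2-yl)hexanoic acid) | Cc1nc2ccc1OC(=O)CCCCCc3ccc(OC(=O)CCCCC2)c(C)n3
A4 | alternative 3 | (2S,3S)-2-(tert-butoxycarbonylamino)oct-6-yn-3-yl oct-6-ynoate | C[C@H](NC(=O)OC(C)(C)C)[C@@H](OC(=O)CCCCC#CC)CCC#CC
A5 | alternative 3 | 22-membered head-to-tail diyne diolide bearing two (1S)-1-(tert-butoxycarbonylamino)ethyl groups | C[C@H](NC(=O)OC(C)(C)C)[C@@H]1CCC#CCCCCC(=O)O[C@@H](CCC#CCCCCC(=O)O1)[C@H](C)NC(=O)OC(C)(C)C
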